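**Retrosynthetic overview**
- Target ⇒ MOM/TES-protected isoflavone. Ring C (the pyranone) is closed last at O1–C8a by SNAr of an α-formyl deoxybenzoin enolate on an aryl fluoride, which fixes the prenyl group at C6.
- Deoxybenzoin ⇒ ring A aryllithium (from 5-fluororesorcinol, prenyl placed para to F) + ring B arylacetic Weinreb amide, made from a chroman-6-carbaldehyde by one-carbon homologation.
- Chroman (ring D) ⇒ 6-endo opening of an (R)-epoxyprenyl group on C3' by the C4' phenol. The epoxide comes from Shi epoxidation of a prenyl arene made by directed ortho-metalation of protected 2,4-dihydroxybenzaldehyde.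
- Feature on which the strategy rests: ring D, the dihydropyran fused to ring B, O1''(on C4')–C2''(CH3)2–C3''H(OH)(R)–C4''H2(on C3'), is a C3' prenyl group oxidised at C3'' and closed through the O1''–C2'' bond.
- Ring order: ring D first (step 8), ring C last (step 18); rings A and B come from the two benzenoid starting materials.

Key step: step 8

Remark: the C3'' descriptor is read as R from the SMILES, and the D-fructose-derived Shi ketone is taken to give the (R)-epoxide of a prenyl arene, as its spiro transition-state model predicts.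

**Step 1**
Reactants: 1 2,4-dihydroxybenzaldehyde
Product: 2 4-formyl-3-hydroxyphenyl N,N-diethylcarbamate
Conditions: Et2NCOCl (1.05 equiv), K2CO3, MeCN, rt → 50 °C
Reagents that add atoms: N,N-diethylcarbamoyl chloride, CCN(CC)C(=O)Cl
Why: Selective O-acylation; the 4-OH is the more acidic phenol and is not hydrogen-bonded to the aldehyde as the 2-OH is, so it should be carbamoylated alone, which installs the group that later directs metalation.

**Step 2**
Reactants: 2 4-formyl-3-hydroxyphenyl N,N-diethylcarbamate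
Product: 3 4-formyl-3-(methoxymethoxy)phenyl N,N-diethylcarbamate
Conditions: MOMCl, iPr2NEt, CH2Cl2, 0 °C → reflux
Reagents that add atoms: chloromethyl methyl ether, COCCl
Why: O-alkylation of the remaining chelated phenol with an α-chloro ether under amine base (MOM protection); carbamate and aldehyde are inert.

**Step 3**
Reactants: 3 4-formyl-3-(methoxymethoxy)phenyl N,N-diethylcarbamate
Product: 4 4-(1,3-dioxolan-2-yl)-3-(methoxymethoxy)phenyl N,N-diethylcarbamate
Conditions: TMSOCH2CH2OTMS, TMSOTf (5 mol%), CH2Cl2, –78 → –20 °C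
Reagents that add atoms: 1,2-bis(trimethylsilyloxy)ethane, C[Si](C)(C)OCCO[Si](C)(C)C
Why: Noyori acetalisation under aprotic conditions at low temperature masks the aldehyde against organolithium, hydride and Oxone without cleaving the aryl MOM ether.

**Step 4**
Reactants: 4 4-(1,3-dioxolan-2-yl)-3-(methoxymethoxy)phenyl N,N-diethylcarbamate; 5 1-bromo-3-methylbut-2-ene (prenyl bromide)
Product: 7 4-(1,3-dioxolan-2-yl)-3-(methoxymethoxy)-2-(3-methylbut-2-en-1-yl)phenyl N,N-diethylcarbamate, via aryllithium 6 (not isolated)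
Conditions: s-BuLi, TMEDA, THF, –78 °C; then CuBr·SMe2 (20 mol%), 5, –78 → –20 °C
Reagents that add atoms: 1-bromo-3-methylbut-2-ene (5), CC(C)=CCBr
Why: Directed ortho-metalation at the one position flanked by both the O-carbamate and the OMOM director, then copper-catalysed allylic substitution on prenyl bromide at the primary carbon, run cold so that anionic ortho-Fries rearrangement does not compete.

**Step 5**
Reactants: 7 4-(1,3-dioxolan-2-yl)-3-(methoxymethoxy)-2-(3-methylbut-2-en-1-yl)phenyl N,N-diethylcarbamate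
Product: 8 4-(1,3-dioxolan-2-yl)-3-(methoxymethoxy)-2-(3-methylbut-2-en-1-yl)phenol
Conditions: LiAlH4, THF, 0 °C → rt; aqueous NaOH work-up
Reagents that add atoms: none
Why: Hydride reduction of the aryl carbamate expels the phenoxide under conditions that leave acetal, MOM ether and the trisubstituted alkene untouched.

**Step 6**
Reactants: 8 4-(1,3-dioxolan-2-yl)-3-(methoxymethoxy)-2-(3-methylbut-2-en-1-yl)phenol
Product: 9 tert-butyl[4-(1,3-dioxolan-2-yl)-3-(methoxymethoxy)-2-(3-methylbut-2-en-1-yl)phenoxy]dimethylsilane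
Conditions: TBSCl, imidazole, DMF, rt
Reagents that add atoms: tert-butyldimethylsilyl chloride, CC(C)(C)[Si](C)(C)Cl
Why: Silylation of the phenol keeps O4' from opening the epoxide during the basic epoxidation and allows its later release by fluoride without base.

**Step 7**
Reactants: 9 tert-butyl[4-(1,3-dioxolan-2-yl)-3-(methoxymethoxy)-2-(3-methylbut-2-en-1-yl)phenoxy]dimethylsilane
Product: 10 tert-butyl[4-(1,3-dioxolan-2-yl)-2-{[(2R)-3,3-dimethyloxiran-2-yl]methyl}-3-(methoxymethoxy)phenoxy]dimethylsilane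
Conditions: D-fructose-derived Shi ketone (30 mol%), Oxone (2KHSO5·KHSO4·K2SO4), K2CO3, Bu4NHSO4 (cat.), MeCN/dimethoxymethane, aqueous Na2B4O7/Na2EDTA buffer (pH 10.5), 0 °C
Reagents that add atoms: potassium peroxymonosulfate (Oxone), [K+].[O-]S(=O)(=O)OO
Why: Shi asymmetric epoxidation; the chiral dioxirane delivers oxygen through a spiro transition state to one face of the trisubstituted alkene, which sets C3'' and is expected to give the (R)-epoxide, while the basic buffer preserves acetal, MOM and aryl silyl ether.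

**Step 8**
Reactants: 10 tert-butyl[4-(1,3-dioxolan-2-yl)-2-{[(2R)-3,3-dimethyloxiran-2-yl]methyl}-3-(methoxymethoxy)phenoxy]dimethylsilane
Product: 12 (3R)-6-(1,3-dioxolan-2-yl)-5-(methoxymethoxy)-2,2-dimethylchroman-3-ol, via epoxy phenol 11 (not isolated)
Conditions: TBAF (1.1 equiv), AcOH (1.2 equiv), THF, 0 °C; then CSA (1.5 equiv), CH2Cl2, 0 °C → rt
Reagents that add atoms: none
Why: Fluoride buffered by AcOH removes the silyl group from O4' and gives phenol 11 in its neutral form, so no phenoxide is present to attack the secondary epoxide carbon; CSA then protonates the epoxide and lengthens the C2''–O bond at the tertiary carbon. The C4' hydroxyl attacks C2'' in a 6-endo-tet closure with SN1-like character, forming O1''–C2'' and ring D; this is the acid-catalysed endo opening of a trisubstituted epoxide by a hydroxyl group, known for ortho-(epoxyprenyl)phenols giving 3-hydroxy-2,2-dimethylchromans. No new stereocentre is formed: C2'' bears two methyl groups and the C3''–O bond is not touched, so the (R) configuration from the Shi epoxidation is carried over with retention. The step needs 6-endo over 5-exo regioselectivity, secured by acid catalysis and the tertiary terminus, and O4' over O2' selectivity, secured by the MOM cap on O2'. A sulfonic acid at 0 °C in aprotic medium should spare the aryl MOM ether, and any dioxolane lost to adventitious water converges on the product of step 9.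

**Step 9**
Reactants: 12 (3R)-6-(1,3-dioxolan-2-yl)-5-(methoxymethoxy)-2,2-dimethylchroman-3-ol
Product: 13 (3R)-3-hydroxy-5-(methoxymethoxy)-2,2-dimethylchroman-6-carbaldehyde
Conditions: 1 M HCl (aq), THF, 0 °C
Reagents that add atoms: water, O
Why: Acid-catalysed acetal hydrolysis; the dioxolane on the electron-rich ring should cleave much faster than the aryl MOM ether in cold dilute acid.

**Step 10**
Reactants: 13 (3R)-3-hydroxy-5-(methoxymethoxy)-2,2-dimethylchroman-6-carbaldehyde
Product: 14 (3R)-5-(methoxymethoxy)-2,2-dimethyl-3-(triethylsilyloxy)chroman-6-carbaldehyde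
Conditions: TESCl, imidazole, DMAP (cat.), DMF, rt
Reagents that add atoms: chlorotriethylsilane, CC[Si](Cl)(CC)CC
Why: Silylation masks the only protic group before the organometallic steps; a TES ether is chosen over an alkyl MOM ether because it falls under the mild acid that removes the aryl MOM groups at the end.

**Step 11**
Reactants: 14 (3R)-5-(methoxymethoxy)-2,2-dimethyl-3-(triethylsilyloxy)chroman-6-carbaldehyde
Product: 15 triethyl{[(3R)-6-ethenyl-5-(methoxymethoxy)-2,2-dimethylchroman-3-yl]oxy}silane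
Conditions: Ph3PCH3Br, KOtBu, THF, 0 °C → rt
Reagents that add atoms: methyltriphenylphosphonium bromide, C[P+](c1ccccc1)(c1ccccc1)c1ccccc1.[Br-]
Why: Wittig methylenation of a non-enolisable aryl aldehyde adds the carbon that becomes C4 of the isoflavone.

**Step 12**
Reactants: 15 triethyl{[(3R)-6-ethenyl-5-(methoxymethoxy)-2,2-dimethylchroman-3-yl]oxy}silane
Product: 17 2-[(3R)-5-(methoxymethoxy)-2,2-dimethyl-3-(triethylsilyloxy)chroman-6-yl]ethanol, via B-alkyl-9-BBN adduct 16 (not isolated)
Conditions: 9-BBN, THF, 0 °C → rt; then NaOH (aq), H2O2, 0 °C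
Reagents that add atoms: hydrogen peroxide, OO
Why: Hydroboration–oxidation; 9-BBN adds anti-Markovnikov to the styrene and oxidative C–B cleavage gives the primary alcohol under conditions that the hindered secondary TES ether should survive.

**Step 13**
Reactants: 17 2-[(3R)-5-(methoxymethoxy)-2,2-dimethyl-3-(triethylsilyloxy)chroman-6-yl]ethanol
Product: 19 2-[(3R)-5-(methoxymethoxy)-2,2-dimethyl-3-(triethylsilyloxy)chroman-6-yl]acetic acid, via arylacetaldehyde 18 (not isolated)
Conditions: TEMPO (20 mol%), PhI(OAc)2 (2.2 equiv), MeCN/pH 7 phosphate buffer, rt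
Reagents that add atoms: water, O
Why: Oxoammonium-catalysed oxidation of the primary alcohol to the aldehyde and, through its hydrate, to the acid under near-neutral conditions that spare the MOM and TES groups.

**Step 14**
Reactants: 19 2-[(3R)-5-(methoxymethoxy)-2,2-dimethyl-3-(triethylsilyloxy)chroman-6-yl]acetic acid
Product: 21 N-methoxy-N-methyl-2-[(3R)-5-(methoxymethoxy)-2,2-dimethyl-3-(triethylsilyloxy)chroman-6-yl]acetamide, via acyl imidazole 20 (not isolated)
Conditions: CDI, CH2Cl2, rt; then MeNH(OMe)·HCl, rt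
Reagents that add atoms: N,O-dimethylhydroxylamine hydrochloride, CNOC.Cl
Why: Amide coupling through the acyl imidazole gives the Weinreb amide without acid or strong base.

**Step 15**
Reactants: 22 5-fluorobenzene-1,3-diol (5-fluororesorcinol)
Product: 23 1-fluoro-3,5-bis(methoxymethoxy)benzene
Conditions: MOMCl, iPr2NEt, CH2Cl2, 0 °C → rt
Reagents that add atoms: chloromethyl methyl ether, COCCl
Why: Double MOM protection gives two coordinating directors for metalation and base-stable phenol protection.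

**Step 16**
Reactants: 23 1-fluoro-3,5-bis(methoxymethoxy)benzene; 5 1-bromo-3-methylbut-2-ene (prenyl bromide)
Product: 25 5-fluoro-1,3-bis(methoxymethoxy)-2-(3-methylbut-2-en-1-yl)benzene, via aryllithium 24 (not isolated)
Conditions: n-BuLi, THF, –40 °C; then CuBr·SMe2 (20 mol%), 5, –78 °C → rt
Reagents that add atoms: 1-bromo-3-methylbut-2-ene (5), CC(C)=CCBr
Why: Directed ortho-metalation under coordination control should take place at the site flanked by both OMOM groups (para to fluorine), and copper-catalysed prenylation then gives a symmetric arene whose two remaining ring hydrogens are equivalent.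

**Step 17**
Reactants: 25 5-fluoro-1,3-bis(methoxymethoxy)-2-(3-methylbut-2-en-1-yl)benzene; 21 N-methoxy-N-methyl-2-[(3R)-5-(methoxymethoxy)-2,2-dimethyl-3-(triethylsilyloxy)chroman-6-yl]acetamide
Product: 27 1-[6-fluoro-2,4-bis(methoxymethoxy)-3-(3-methylbut-2-en-1-yl)phenyl]-2-[(3R)-5-(methoxymethoxy)-2,2-dimethyl-3-(triethylsilyloxy)chroman-6-yl]ethanone, via aryllithium 26 (not isolated)
Conditions: 25 (1.3 equiv), n-BuLi, THF, –78 °C; then 21, –78 → –50 °C; aq. NH4Cl
Reagents that add atoms: none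
Why: Weinreb ketone synthesis; lithiation occurs at the only kind of ring C–H left (between F and OMOM), the aryllithium adds once to the amide to give a chelated tetrahedral intermediate, and –78 °C prevents loss of LiF to an aryne.

**Step 18**
Reactants: 27 1-[6-fluoro-2,4-bis(methoxymethoxy)-3-(3-methylbut-2-en-1-yl)phenyl]-2-[(3R)-5-(methoxymethoxy)-2,2-dimethyl-3-(triethylsilyloxy)chroman-6-yl]ethanone
Product: 29 5,7-bis(methoxymethoxy)-3-[(3R)-5-(methoxymethoxy)-2,2-dimethyl-3-(triethylsilyloxy)chroman-6-yl]-6-(3-methylbut-2-en-1-yl)-4H-chromen-4-one, via sodium formyl enolate 28 (not isolated)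
Conditions: NaH, HCO2Et, THF, 0 °C → rt; then DMF, 80 °C
Reagents that add atoms: ethyl formate, CCOC=O
Why: Claisen C-formylation of the deoxybenzoin gives the hydroxymethylene enolate, whose oxygen displaces the ortho fluoride activated by the aryl ketone (intramolecular SNAr, as in chromone syntheses from 2-fluoroaryl 1,3-dicarbonyls), closing ring C at O1–C8a with the prenyl group locked at C6.

**Step 19**
Reactants: 29 5,7-bis(methoxymethoxy)-3-[(3R)-5-(methoxymethoxy)-2,2-dimethyl-3-(triethylsilyloxy)chroman-6-yl]-6-(3-methylbut-2-en-1-yl)-4H-chromen-4-one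
Product: 30 5,7-dihydroxy-3-[(3R)-3,5-dihydroxy-2,2-dimethylchroman-6-yl]-6-(3-methylbut-2-en-1-yl)-4H-chromen-4-one (target)
Conditions: HCl (3 M in MeOH), rt → 40 °C
Reagents that add atoms: none
Why: Acid-catalysed methanolysis removes the three aryl MOM acetals and the TES ether in one operation under conditions commonly tolerated by C-prenyl phenols; C3'' is a non-epimerisable carbinol.

**Compound list**
1 | 2,4-dihydroxybenzaldehyde | O=Cc1ccc(O)cc1O | starting material
2 | 4-formyl-3-hydroxyphenyl N,N-diethylcarbamate | CCN(CC)C(=O)Oc1ccc(C=O)c(O)c1 | intermediate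
3 | 4-formyl-3-(methoxymethoxy)phenyl N,N-diethylcarbamate | CCN(CC)C(=O)Oc1ccc(C=O)c(OCOC)c1 | intermediate
4 | 4-(1,3-dioxolan-2-yl)-3-(methoxymethoxy)phenyl N,N-diethylcarbamate | CCN(CC)C(=O)Oc1ccc(C2OCCO2)c(OCOC)c1 | intermediate
5 | 1-bromo-3-methylbut-2-ene | CC(C)=CCBr | starting material
6 | [6-(diethylcarbamoyloxy)-3-(1,3-dioxolan-2-yl)-2-(methoxymethoxy)phenyl]lithium | CCN(CC)C(=O)Oc1ccc(C2OCCO2)c(OCOC)c1[Li] | intermediate (not isolated)
7 | 4-(1,3-dioxolan-2-yl)-3-(methoxymethoxy)-2-(3-methylbut-2-en-1-yl)phenyl N,N-diethylcarbamate | CCN(CC)C(=O)Oc1ccc(C2OCCO2)c(OCOC)c1CC=C(C)C | intermediate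
8 | 4-(1,3-dioxolan-2-yl)-3-(methoxymethoxy)-2-(3-methylbut-2-en-1-yl)phenol | COCOc1c(C2OCCO2)ccc(O)c1CC=C(C)C | intermediate
9 | tert-butyl[4-(1,3-dioxolan-2-yl)-3-(methoxymethoxy)-2-(3-methylbut-2-en-1-yl)phenoxy]dimethylsilane | COCOc1c(C2OCCO2)ccc(O[Si](C)(C)C(C)(C)C)c1CC=C(C)C | intermediate
10 | tert-butyl[4-(1,3-dioxolan-2-yl)-2-{[(2R)-3,3-dimethyloxiran-2-yl]methyl}-3-(methoxymethoxy)phenoxy]dimethylsilane | COCOc1c(C2OCCO2)ccc(O[Si](C)(C)C(C)(C)C)c1C[C@H]1OC1(C)C | intermediate
11 | 4-(1,3-dioxolan-2-yl)-2-{[(2R)-3,3-dimethyloxiran-2-yl]methyl}-3-(methoxymethoxy)phenol | COCOc1c(C2OCCO2)ccc(O)c1C[C@H]1OC1(C)C | intermediate (not isolated)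
12 | (3R)-6-(1,3-dioxolan-2-yl)-5-(methoxymethoxy)-2,2-dimethylchroman-3-ol | COCOc1c(C2OCCO2)ccc2c1C[C@@H](O)C(C)(C)O2 | intermediate
13 | (3R)-3-hydroxy-5-(methoxymethoxy)-2,2-dimethylchroman-6-carbaldehyde | COCOc1c(C=O)ccc2c1C[C@@H](O)C(C)(C)O2 | intermediate
14 | (3R)-5-(methoxymethoxy)-2,2-dimethyl-3-(triethylsilyloxy)chroman-6-carbaldehyde | COCOc1c(C=O)ccc2c1C[C@@H](O[Si](CC)(CC)CC)C(C)(C)O2 | intermediate
15 | triethyl{[(3R)-6-ethenyl-5-(methoxymethoxy)-2,2-dimethylchroman-3-yl]oxy}silane | COCOc1c(C=C)ccc2c1C[C@@H](O[Si](CC)(CC)CC)C(C)(C)O2 | intermediate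
16 | 9-{2-[(3R)-5-(methoxymethoxy)-2,2-dimethyl-3-(triethylsilyloxy)chroman-6-yl]ethyl}-9-borabicyclo[3.3.1]nonane | COCOc1c(CCB2C3CCCC2CCC3)ccc2c1C[C@@H](O[Si](CC)(CC)CC)C(C)(C)O2 | intermediate (not isolated)
17 | 2-[(3R)-5-(methoxymethoxy)-2,2-dimethyl-3-(triethylsilyloxy)chroman-6-yl]ethanol | COCOc1c(CCO)ccc2c1C[C@@H](O[Si](CC)(CC)CC)C(C)(C)O2 | intermediate
18 | 2-[(3R)-5-(methoxymethoxy)-2,2-dimethyl-3-(triethylsilyloxy)chroman-6-yl]acetaldehyde | COCOc1c(CC=O)ccc2c1C[C@@H](O[Si](CC)(CC)CC)C(C)(C)O2 | intermediate (not isolated)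
19 | 2-[(3R)-5-(methoxymethoxy)-2,2-dimethyl-3-(triethylsilyloxy)chroman-6-yl]acetic acid | COCOc1c(CC(=O)O)ccc2c1C[C@@H](O[Si](CC)(CC)CC)C(C)(C)O2 | intermediate
20 | 1-(1H-imidazol-1-yl)-2-[(3R)-5-(methoxymethoxy)-2,2-dimethyl-3-(triethylsilyloxy)chroman-6-yl]ethanone | COCOc1c(CC(=O)n2ccnc2)ccc2c1C[C@@H](O[Si](CC)(CC)CC)C(C)(C)O2 | intermediate (not isolated)
21 | N-methoxy-N-methyl-2-[(3R)-5-(methoxymethoxy)-2,2-dimethyl-3-(triethylsilyloxy)chroman-6-yl]acetamide | COCOc1c(CC(=O)N(C)OC)ccc2c1C[C@@H](O[Si](CC)(CC)CC)C(C)(C)O2 | intermediate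
22 | 5-fluorobenzene-1,3-diol | Oc1cc(O)cc(F)c1 | starting material
23 | 1-fluoro-3,5-bis(methoxymethoxy)benzene | COCOc1cc(F)cc(OCOC)c1 | intermediate
24 | [4-fluoro-2,6-bis(methoxymethoxy)phenyl]lithium | COCOc1cc(F)cc(OCOC)c1[Li] | intermediate (not isolated)
25 | 5-fluoro-1,3-bis(methoxymethoxy)-2-(3-methylbut-2-en-1-yl)benzene | COCOc1cc(F)cc(OCOC)c1CC=C(C)C | intermediate
26 | [6-fluoro-2,4-bis(methoxymethoxy)-3-(3-methylbut-2-en-1-yl)phenyl]lithium | COCOc1cc(F)c([Li])c(OCOC)c1CC=C(C)C | intermediate (not isolated)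
27 | 1-[6-fluoro-2,4-bis(methoxymethoxy)-3-(3-methylbut-2-en-1-yl)phenyl]-2-[(3R)-5-(methoxymethoxy)-2,2-dimethyl-3-(triethylsilyloxy)chroman-6-yl]ethanone | COCOc1cc(F)c(C(=O)Cc2ccc3c(c2OCOC)C[C@@H](O[Si](CC)(CC)CC)C(C)(C)O3)c(OCOC)c1CC=C(C)C | intermediate
28 | sodium 3-[6-fluoro-2,4-bis(methoxymethoxy)-3-(3-methylbut-2-en-1-yl)phenyl]-2-[(3R)-5-(methoxymethoxy)-2,2-dimethyl-3-(triethylsilyloxy)chroman-6-yl]-3-oxoprop-1-en-1-olate | COCOc1cc(F)c(C(=O)C(=C[O-])c2ccc3c(c2OCOC)C[C@@H](O[Si](CC)(CC)CC)C(C)(C)O3)c(OCOC)c1CC=C(C)C.[Na+] | intermediate (not isolated)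
29 | 5,7-bis(methoxymethoxy)-3-[(3R)-5-(methoxymethoxy)-2,2-dimethyl-3-(triethylsilyloxy)chroman-6-yl]-6-(3-methylbut-2-en-1-yl)-4H-chromen-4-one | COCOc1cc2occ(-c3ccc4c(c3OCOC)C[C@@H](O[Si](CC)(CC)CC)C(C)(C)O4)c(=O)c2c(OCOC)c1CC=C(C)C | intermediate
30 | 5,7-dihydroxy-3-[(3R)-3,5-dihydroxy-2,2-dimethylchroman-6-yl]-6-(3-methylbut-2-en-1-yl)-4H-chromen-4-one | CC(C)=CCc1c(O)cc2occ(-c3ccc4c(c3O)C[C@@H](O)C(C)(C)O4)c(=O)c2c1O | target

**Step count**
Total: 19 steps. Longest linear sequence: 17 steps (steps 1–14, then 17, 18, 19); steps 15–16 make the ring A fragment.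

**Steps most likely to fail**

1. Step 8. The phenol may attack the secondary epoxide carbon in the 5-exo mode, giving the hydroxyisopropyl dihydrobenzofuran skeleton, or the acid may strip the MOM cap before ring closure so that O2' competes. The fallback builds ring D without a phenol/epoxide closure. It sets out from phenol 8, which is cyclised oxidatively with DDQ (toluene, 80 °C) to 6-(1,3-dioxolan-2-yl)-5-(methoxymethoxy)-2,2-dimethyl-2H-chromene F1. Jacobsen–Katsuki epoxidation with the (R,R)-Mn(salen)Cl complex (NaOCl, 4-phenylpyridine N-oxide, CH2Cl2, 0 °C) is expected to give (3R,4R)-6-(1,3-dioxolan-2-yl)-3,4-epoxy-5-(methoxymethoxy)-2,2-dimethylchroman F2. Hydride opening at the benzylic C4 (LiAlH4, THF, 0 °C) leaves the C3–O bond intact and comes back to the route at 12.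

2. Step 17. The hindered, basic aryllithium may deprotonate the benzylic α-CH2 of the amide instead of adding to it, and it may lose LiF to an aryne if the temperature drifts. The fallback replaces acyl substitution by 1,2-addition and oxidation. It sets out from alcohol 17, which is oxidised with Dess–Martin periodinane to aldehyde 18, here isolated. Aryllithium 26 is added at –78 °C to give 1-[6-fluoro-2,4-bis(methoxymethoxy)-3-(3-methylbut-2-en-1-yl)phenyl]-2-[(3R)-5-(methoxymethoxy)-2,2-dimethyl-3-(triethylsilyloxy)chroman-6-yl]ethanol F3 as a mixture of carbinol epimers. A second Dess–Martin oxidation comes back to the route at 27.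

3. Step 18. Fluoride displacement on the donor-substituted ring may be slow, so that deformylation (retro-Claisen) or intermolecular attack by ethoxide takes over. The fallback puts the ring oxygen in first and closes ring C the classical way. It sets out from 27, which is treated with an α-effect hydroxide surrogate (acetohydroxamic acid, K2CO3, DMSO, 80 °C) to give 1-[6-hydroxy-2,4-bis(methoxymethoxy)-3-(3-methylbut-2-en-1-yl)phenyl]-2-[(3R)-5-(methoxymethoxy)-2,2-dimethyl-3-(triethylsilyloxy)chroman-6-yl]ethanone F4. Condensation with DMF dimethyl acetal (toluene, 90 °C; enaminone formation, then addition–elimination by the phenol) comes back to the route at 29.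

**Further compounds**
F1 | step 8 | 6-(1,3-dioxolan-2-yl)-5-(methoxymethoxy)-2,2-dimethyl-2H-chromene | COCOc1c(C2OCCO2)ccc2c1C=CC(C)(C)O2
F2 | step 8 | (3R,4R)-6-(1,3-dioxolan-2-yl)-3,4-epoxy-5-(methoxymethoxy)-2,2-dimethylchroman | COCOc1c(C2OCCO2)ccc2c1[C@H]1O[C@H]1C(C)(C)O2
F3 | step 17 | 1-[6-fluoro-2,4-bis(methoxymethoxy)-3-(3-methylbut-2-en-1-yl)phenyl]-2-[(3R)-5-(methoxymethoxy)-2,2-dimethyl-3-(triethylsilyloxy)chroman-6-yl]ethanol | COCOc1cc(F)c(C(O)Cc2ccc3c(c2OCOC)C[C@@H](O[Si](CC)(CC)CC)C(C)(C)O3)c(OCOC)c1CC=C(C)C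
F4 | step 18 | 1-[6-hydroxy-2,4-bis(methoxymethoxy)-3-(3-methylbut-2-en-1-yl)phenyl]-2-[(3R)-5-(methoxymethoxy)-2,2-dimethyl-3-(triethylsilyloxy)chroman-6-yl]ethanone | COCOc1cc(O)c(C(=O)Cc2ccc3c(c2OCOC)C[C@@H](O[Si](CC)(CC)CC)C(C)(C)O3)c(OCOC)c1CC=C(C)C
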